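**Retrosynthetic overview**

Target 25 ⇐ acyl removal and acylative dynamic kinetic resolution at the lactol carbon ⇐ racemic lactol 23 ⇐ double benzylic bromination and hydrolysis of the methylene-level lactone 18 (lactone CH2 → CH(OH), ring B CH3 → CH2OH).
Ring D of 18 ⇐ depsidone acid 15 + CH2Br2: the acetal carbon of ring D sits on the one ring B carbon between the carboxyl-bearing carbon and the carbon carrying the diaryl ether oxygen, and in 15 this is the only C–H ortho to the carboxyl group.
Ring C (seven-membered depsidone ring) of 15 ⇐ lactonisation of a diaryl ether acid ⇐ SNAr of ring B hydroquinone 9 on ring A aryl fluoride 5.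
Ring A piece 5 ⇐ 3-fluoro-5-methylanisole (bromination, ortho-lithiation/formylation, carbonylation); ring B piece 9 ⇐ methyl 2,4-dihydroxy-3-methylbenzoate (4-O-benzylation, Elbs hydroxylation).
Order of ring formation: rings A and B are bought as arenes, ring C is closed in step 8, ring D in step 10.

Key step: step 10

Remark on the chemistry (assumption): the lactol carbon of the target is (S); free lactols of the 3-hydroxyphthalide type racemise by ring–chain tautomerism under base or acid, so it is assumed that 25 keeps its configuration in cold, neutral, aprotic solution for the time of isolation. The sense of induction of the catalyst in step 15 is to be assigned on the first run, and the enantiomeric catalyst is used if needed.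

**Route**

Step 1
Reactants: 1 3-fluoro-5-methylanisole
Product: 2 4-bromo-3-fluoro-5-methylanisole
Conditions: N-bromosuccinimide, MeCN, 0 °C → rt
Reagents that add atoms: N-bromosuccinimide, O=C1CCC(=O)N1Br
Why: Electrophilic aromatic bromination of an anisole goes para to the methoxy group (as with other 3,5-disubstituted anisoles in MeCN), and minor ortho isomers are removed by chromatography.

Step 2
Reactants: 2 4-bromo-3-fluoro-5-methylanisole
Product: 4 3-bromo-2-fluoro-6-methoxy-4-methylbenzaldehyde, via aryllithium 3 (not isolated)
Conditions: LiN(iPr)2, THF, −78 °C; DMF, −78 °C → 0 °C; aq. NH4Cl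
Reagents that add atoms: N,N-dimethylformamide, CN(C)C=O
Why: Directed ortho-lithiation removes the hydrogen flanked by fluorine and methoxy, by far the most acidic one, at a temperature that avoids LiF loss and bromine migration, and DMF formylates the aryllithium.

Step 3
Reactants: 4 3-bromo-2-fluoro-6-methoxy-4-methylbenzaldehyde
Product: 5 benzyl 2-fluoro-3-formyl-4-methoxy-6-methylbenzoate
Conditions: Pd(OAc)2 (3 mol%), Xantphos [4,5-bis(diphenylphosphino)-9,9-dimethylxanthene], CO (1 atm), BnOH (1.5 equiv), Et3N, toluene, 90 °C
Reagents that add atoms: carbon monoxide, [C-]#[O+]; benzyl alcohol, OCc1ccccc1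
Why: Pd-catalysed alkoxycarbonylation of an aryl bromide tolerates the aldehyde and the two ortho substituents with a wide-bite-angle ligand, and the neutral alcohol with Et3N in toluene should not displace the fluoride.

Step 4
Reactants: 6 methyl 2,4-dihydroxy-3-methylbenzoate
Product: 7 methyl 4-(benzyloxy)-2-hydroxy-3-methylbenzoate
Conditions: BnBr (1.05 equiv), K2CO3, acetone, reflux
Reagents that add atoms: benzyl bromide, BrCc1ccccc1
Why: Williamson etherification is selective for the 4-hydroxyl because the 2-hydroxyl is hydrogen-bonded to the ester carbonyl and flanked on both sides.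

Step 5
Reactants: 7 methyl 4-(benzyloxy)-2-hydroxy-3-methylbenzoate
Product: 9 methyl 4-(benzyloxy)-2,5-dihydroxy-3-methylbenzoate, via aryl potassium sulfate 8 (not isolated)
Conditions: K2S2O8, aq. NaOH, pyridine, 0 °C → rt, N2; then aq. HCl, 70 °C
Reagents that add atoms: potassium peroxodisulfate, [K+].[K+].[O-]S(=O)(=O)OOS(=O)(=O)[O-]
Why: Elbs persulfate oxidation: the phenoxide of the 2-hydroxyl attacks peroxodisulfate through its para carbon (both ortho carbons are substituted), and dilute acid hydrolyses the aryl sulfate to the hydroquinone; unreacted 7 is recovered.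

Step 6
Reactants: 5 benzyl 2-fluoro-3-formyl-4-methoxy-6-methylbenzoate; 9 methyl 4-(benzyloxy)-2,5-dihydroxy-3-methylbenzoate
Product: 11 benzyl 2-[2-(benzyloxy)-4-methoxy-5-(methoxycarbonyl)-3-methylphenoxy]-3-formyl-4-methoxy-6-methylbenzoate, via diaryl ether phenol 10 (not isolated)
Conditions: K2CO3, DMF, 60 °C, N2; then MeI, 50 °C
Reagents that add atoms: iodomethane, CI
Why: Nucleophilic aromatic substitution: the fluoride of 5, activated by the ortho formyl and ortho ester groups, is displaced by the unhindered 5-phenoxide of 9 (the 2-hydroxyl is chelated and flanked on both sides), and Williamson methylation of that remaining phenol in the same pot protects it for the key step.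

Step 7
Reactants: 11 benzyl 2-[2-(benzyloxy)-4-methoxy-5-(methoxycarbonyl)-3-methylphenoxy]-3-formyl-4-methoxy-6-methylbenzoate
Product: 12 3-formyl-2-[2-hydroxy-4-methoxy-5-(methoxycarbonyl)-3-methylphenoxy]-4-methoxy-6-methylbenzoic acid
Conditions: H2 (1 atm), Pd/C (10%), EtOAc, rt
Reagents that add atoms: none
Why: Catalytic hydrogenolysis removes the benzyl ester and the benzyl ether together, and the aryl aldehyde, flanked by two oxygen substituents, should survive these mild conditions as formyl groups do in depside chemistry.

Step 8
Reactants: 12 3-formyl-2-[2-hydroxy-4-methoxy-5-(methoxycarbonyl)-3-methylphenoxy]-4-methoxy-6-methylbenzoic acid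
Product: 14 methyl 4-formyl-3,8-dimethoxy-1,9-dimethyl-11-oxo-11H-dibenzo[b,e][1,4]dioxepine-7-carboxylate, via mixed trifluoroacetic anhydride 13 (not isolated)
Conditions: (CF3CO)2O, toluene–CH2Cl2, 0 °C → rt
Reagents that add atoms: none
Why: Lactonisation through the mixed anhydride is the standard depsidone ring closure; the diaryl ether holds the phenol next to the activated acyl group, so the seven-membered ring C closes in preference to intermolecular acylation.

Step 9
Reactants: 14 methyl 4-formyl-3,8-dimethoxy-1,9-dimethyl-11-oxo-11H-dibenzo[b,e][1,4]dioxepine-7-carboxylate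
Product: 15 4-formyl-3,8-dimethoxy-1,9-dimethyl-11-oxo-11H-dibenzo[b,e][1,4]dioxepine-7-carboxylic acid
Conditions: LiI (5 equiv), EtOAc, reflux, dark; then 1 M HCl
Reagents that add atoms: none
Why: SN2 dealkylation of the methyl ester by iodide at the methyl carbon frees the ring B carboxyl without a nucleophile at acyl carbon, so the depsidone aryl ester, which offers iodide no alkyl carbon, stays closed.

Step 10
Reactants: 15 4-formyl-3,8-dimethoxy-1,9-dimethyl-11-oxo-11H-dibenzo[b,e][1,4]dioxepine-7-carboxylic acid; 16 dibromomethane
Product: 18 depsidone 15 with a gamma-lactone ring D fused at C6–C7 (C7 carbonyl, C6 CH2–O; methylene oxidation level), via ortho-bromomethyl carboxylate 17 (not isolated)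
Conditions: Pd(OAc)2 (10 mol%), K2HPO4 (3 equiv), CH2Br2 (solvent), 140 °C, sealed tube
Reagents that add atoms: dibromomethane, BrCBr
Why: The carboxylate of 15 binds divalent palladium and a concerted metalation–deprotonation at the only ortho C–H gives a five-membered palladacycle; oxidative addition of CH2Br2 (to tetravalent palladium) and reductive elimination form the aryl–CH2Br bond of 17, and the carboxylate then displaces the second bromide. The closest known reaction type is the Pd(OAc)2/K2HPO4 ortho C–H alkylation–lactonisation of benzoic acids with dihalomethanes to phthalides. Ring D closes by intramolecular SN2 O-alkylation in the 5-exo-tet mode. No stereocentre is formed. The step needs site selectivity, which the substrate secures: the other ortho position of the carboxylate carries the methoxy group, there is only one carboxylate, and the aryl ester, the aldehyde and the aryl methyl groups do not direct palladation. The weak base K2HPO4 in a non-nucleophilic medium should leave the depsidone ester closed.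

Step 11
Reactants: 18 lactone-fused depsidone (3,8-dimethoxy)
Product: 20 3,8-dihydroxy analogue of 18, via aryloxyboron dichloride 19 (not isolated)
Conditions: BCl3 (4 equiv), CH2Cl2, −78 °C → 0 °C; then H2O
Reagents that add atoms: none
Why: BCl3 cleaves aryl methyl ethers ortho to a carbonyl group through a six-membered boron chelate, which holds for both methoxy groups (ortho to the formyl group on ring A, ortho to the lactone carbonyl on ring B), while esters and lactones are untouched at 0 °C.

Step 12
Reactants: 20 3,8-dihydroxy lactone-fused depsidone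
Product: 21 3,8-di-O-acetate of 20 with the formyl group as its geminal diacetate
Conditions: Ac2O, H2SO4 (cat.), 0 °C → rt
Reagents that add atoms: acetic anhydride, CC(=O)OC(C)=O
Why: Acid-catalysed acetylation converts both phenols into aryl acetates and the aldehyde into its acylal, which removes the abstractable formyl hydrogen and the bromination-prone phenol rings before the radical step.

Step 13
Reactants: 21 di-O-acetate geminal diacetate
Product: 22 dibromide of 21 (ring B CH2Br; lactone CHBr, racemic)
Conditions: N-bromosuccinimide (2.1 equiv), 2,2'-azobis(2-methylpropionitrile) (cat.), PhCF3, 85 °C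
Reagents that add atoms: N-bromosuccinimide, O=C1CCC(=O)N1Br
Why: Wohl–Ziegler bromination: the bromine atom abstracts hydrogen from the lactone CH2 (benzylic and alpha to oxygen) and from the ring B methyl, while the ring A methyl, ortho to the ester carbonyl and para to the electron-poor acylal carbon, is polarity-mismatched and should react last; the CHBr centre forms racemic.

Step 14
Reactants: 22 dibromide
Product: 23 racemic target (racemic lactol)
Conditions: H2O–1,4-dioxane (1:2), 60 °C; then 2 M HCl, 70 °C, dilute solution
Reagents that add atoms: water, O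
Why: Solvolysis converts the 3-bromophthalide into the lactol and the benzylic bromide into the alcohol, and dilute acid then hydrolyses the aryl acetates and the acylal, conditions that the hindered depsidone ester should survive; the lactol is racemic.

Step 15
Reactants: 23 racemic target
Product: 24 (S)-lactol O-propanoate of the target carrying propanoates also on both phenols and on the CH2OH group
Conditions: (2S,3R)-HyperBTM [(2S,3R)-3-isopropyl-2-phenyl-3,4-dihydro-2H-benzo[4,5]thiazolo[3,2-a]pyrimidine] (5 mol%), (EtCO)2O (6 equiv), iPr2NEt (6 equiv), CHCl3, −40 °C → 0 °C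
Reagents that add atoms: propanoic anhydride, CCC(=O)OC(=O)CC
Why: Acylative dynamic kinetic resolution of a 3-hydroxyphthalide by a chiral isothiourea: base-mediated ring–chain tautomerism interconverts the lactol enantiomers while the chiral acyl isothiouronium ion acylates one of them faster, so the lactol carbon is fixed as the (S)-ester under catalyst control, and the primary alcohol and the two phenols are acylated alongside without stereochemical consequence.

Step 16
Reactants: 24 (S)-tetrapropanoate
Product: 25 target, (S)-lactol
Conditions: Candida antarctica lipase B (immobilised), n-BuOH (20 equiv), tert-butyl methyl ether, 20 °C; cold filtration and evaporation below 0 °C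
Reagents that add atoms: none
Why: Lipase-catalysed alcoholysis in an organic solvent cleaves each ester at its acyl carbon, so no bond to the lactol carbon is broken and the (S) configuration is retained, and the medium holds neither base nor acid to open the lactol.

**Compound list**

1 | 3-fluoro-5-methylanisole | COc1cc(C)cc(F)c1 | starting material
2 | 4-bromo-3-fluoro-5-methylanisole | COc1cc(C)c(Br)c(F)c1 | intermediate
3 | (3-bromo-2-fluoro-6-methoxy-4-methylphenyl)lithium (not isolated) | COc1cc(C)c(Br)c(F)c1[Li] | intermediate
4 | 3-bromo-2-fluoro-6-methoxy-4-methylbenzaldehyde | COc1cc(C)c(Br)c(F)c1C=O | intermediate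
5 | benzyl 2-fluoro-3-formyl-4-methoxy-6-methylbenzoate | COc1cc(C)c(C(=O)OCc2ccccc2)c(F)c1C=O | intermediate
6 | methyl 2,4-dihydroxy-3-methylbenzoate | COC(=O)c1ccc(O)c(C)c1O | starting material
7 | methyl 4-(benzyloxy)-2-hydroxy-3-methylbenzoate | COC(=O)c1ccc(OCc2ccccc2)c(C)c1O | intermediate
8 | potassium 2-(benzyloxy)-4-hydroxy-5-(methoxycarbonyl)-3-methylphenyl sulfate (not isolated) | COC(=O)c1cc(OS(=O)(=O)[O-])c(OCc2ccccc2)c(C)c1O.[K+] | intermediate
9 | methyl 4-(benzyloxy)-2,5-dihydroxy-3-methylbenzoate | COC(=O)c1cc(O)c(OCc2ccccc2)c(C)c1O | intermediate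
10 | benzyl 2-[2-(benzyloxy)-4-hydroxy-5-(methoxycarbonyl)-3-methylphenoxy]-3-formyl-4-methoxy-6-methylbenzoate (not isolated) | COC(=O)c1cc(Oc2c(C=O)c(OC)cc(C)c2C(=O)OCc2ccccc2)c(OCc2ccccc2)c(C)c1O | intermediate
11 | benzyl 2-[2-(benzyloxy)-4-methoxy-5-(methoxycarbonyl)-3-methylphenoxy]-3-formyl-4-methoxy-6-methylbenzoate | COC(=O)c1cc(Oc2c(C=O)c(OC)cc(C)c2C(=O)OCc2ccccc2)c(OCc2ccccc2)c(C)c1OC | intermediate
12 | 3-formyl-2-[2-hydroxy-4-methoxy-5-(methoxycarbonyl)-3-methylphenoxy]-4-methoxy-6-methylbenzoic acid | COC(=O)c1cc(Oc2c(C=O)c(OC)cc(C)c2C(=O)O)c(O)c(C)c1OC | intermediate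
13 | mixed anhydride of 12 with trifluoroacetic acid (not isolated) | COC(=O)c1cc(Oc2c(C=O)c(OC)cc(C)c2C(=O)OC(=O)C(F)(F)F)c(O)c(C)c1OC | intermediate
14 | methyl 4-formyl-3,8-dimethoxy-1,9-dimethyl-11-oxo-11H-dibenzo[b,e][1,4]dioxepine-7-carboxylate | Cc1cc(OC)c(C=O)c2c1C(=O)Oc1c(C)c(OC)c(C(=O)OC)cc1O2 | intermediate
15 | 4-formyl-3,8-dimethoxy-1,9-dimethyl-11-oxo-11H-dibenzo[b,e][1,4]dioxepine-7-carboxylic acid | Cc1cc(OC)c(C=O)c2c1C(=O)Oc1c(C)c(OC)c(C(=O)O)cc1O2 | intermediate
16 | dibromomethane | BrCBr | starting material
17 | potassium 6-(bromomethyl)-4-formyl-3,8-dimethoxy-1,9-dimethyl-11-oxo-11H-dibenzo[b,e][1,4]dioxepine-7-carboxylate (not isolated) | Cc1cc(OC)c(C=O)c2c1C(=O)Oc1c(C)c(OC)c(C(=O)[O-])c(CBr)c1O2.[K+] | intermediate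
18 | depsidone with gamma-lactone ring D fused at C6–C7, methylene level (3,8-dimethoxy, 4-formyl, 1,9-dimethyl) | Cc1cc(OC)c(C=O)c2c1C(=O)Oc1c(C)c(OC)c3c(c1O2)COC3=O | intermediate
19 | bis(dichloroboryl) ether of 20 (not isolated) | Cc1cc(OB(Cl)Cl)c(C=O)c2c1C(=O)Oc1c(C)c(OB(Cl)Cl)c3c(c1O2)COC3=O | intermediate
20 | 3,8-dihydroxy analogue of 18 | Cc1cc(O)c(C=O)c2c1C(=O)Oc1c(C)c(O)c3c(c1O2)COC3=O | intermediate
21 | 3,8-di-O-acetate of 20 with the formyl group as geminal diacetate | Cc1cc(OC(C)=O)c(C(OC(C)=O)OC(C)=O)c2c1C(=O)Oc1c(C)c(OC(C)=O)c3c(c1O2)COC3=O | intermediate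
22 | dibromide of 21 (ring B CH2Br, lactone CHBr, racemic) | Cc1cc(OC(C)=O)c(C(OC(C)=O)OC(C)=O)c2c1C(=O)Oc1c(CBr)c(OC(C)=O)c3c(c1O2)C(Br)OC3=O | intermediate
23 | racemic target (racemic lactol) | Cc1cc(O)c(C=O)c2c1C(=O)Oc1c(CO)c(O)c3c(c1O2)C(O)OC3=O | intermediate
24 | (S)-lactol O-propanoate of the target, with propanoates on both phenols and on the CH2OH group | Cc1cc(OC(=O)CC)c(C=O)c2c1C(=O)Oc1c(COC(=O)CC)c(OC(=O)CC)c3c(c1O2)[C@@H](OC(=O)CC)OC3=O | intermediate
25 | target, (S)-lactol (salazinic acid constitution) | Cc1cc(O)c(C=O)c2c1C(=O)Oc1c(CO)c(O)c3c(c1O2)[C@@H](O)OC3=O | target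

**Step count and risks**

Total step count: 16. Longest linear sequence: 14 steps (steps 1–3, then 6–16); the ring B branch (steps 4–5) joins at step 6.

The three steps most likely to fail:

Step 10. Palladation at the C–H wedged between the carboxylate and the aryloxy group may be too slow. O-alkylation of the carboxylate by CH2Br2, decarbonylation of the free aldehyde, or opening of the depsidone ring at 140 °C could then take over. The fallback sets out from 9 and 5 and comes back at 18; it puts the one-carbon unit on ring B before the rings are joined. Magnesium-mediated ortho-formylation of 9 (MgCl2, Et3N, paraformaldehyde, MeCN, reflux) can only occur at C6 and should give methyl 4-(benzyloxy)-6-formyl-2,5-dihydroxy-3-methylbenzoate F1. NaBH4 in MeOH reduces it to methyl 4-(benzyloxy)-2,5-dihydroxy-6-(hydroxymethyl)-3-methylbenzoate F2, which lactonises on acidification to 5-(benzyloxy)-4,7-dihydroxy-6-methylisobenzofuran-1(3H)-one F3. SNAr with 5 (K2CO3, DMF, 60 °C) at the unchelated 4-hydroxyl gives the diaryl ether phenol F4, and MeI in the same pot gives its 7-O-methyl ether F5. Hydrogenolysis (H2, Pd/C, EtOAc) gives the seco acid F6, and trifluoroacetic anhydride closes ring C to give 18.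

Step 13. Hydrogen abstraction may not discriminate well enough between the ring B methyl and the ring A methyl, or may run on to the dibromomethyl stage. The fallback sets out from 18 and comes back at 23; it reverses the order of phenol deprotection and C–H oxidation, so that the radical step runs on the bis(methyl ether). There the ring B methyl has an ortho methoxy donor and the rings carry no acetates. Ac2O with catalytic H2SO4 masks only the aldehyde and gives the geminal diacetate of 18 F7. N-bromosuccinimide with 2,2'-azobis(2-methylpropionitrile) in PhCF3 gives the dibromide of F7 F8. Aqueous dioxane at 70 °C gives the racemic 3,8-di-O-methyl ether of the target F9. BCl3 in CH2Cl2 followed by water then gives 23.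

Step 16. The free lactol may lose its configuration by ring–chain tautomerism during or after deacylation. The lipase may also fail to accept the (S)-lactol ester or the hindered aryl ester. The fallback sets out from 23 and comes back at 25. The enantiomers of the racemic lactol are separated directly by preparative chromatography on a polysaccharide chiral stationary phase at low temperature with a neutral or weakly acidic eluent. The (S)-enantiomer is collected cold as 25, and the unwanted enantiomer is left to racemise and is re-injected. This fallback also bypasses step 15.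

**Further compounds**

F1 | step 10 | methyl 4-(benzyloxy)-6-formyl-2,5-dihydroxy-3-methylbenzoate | COC(=O)c1c(C=O)c(O)c(OCc2ccccc2)c(C)c1O
F2 | step 10 | methyl 4-(benzyloxy)-2,5-dihydroxy-6-(hydroxymethyl)-3-methylbenzoate | COC(=O)c1c(CO)c(O)c(OCc2ccccc2)c(C)c1O
F3 | step 10 | 5-(benzyloxy)-4,7-dihydroxy-6-methylisobenzofuran-1(3H)-one | O=C1OCc2c(O)c(OCc3ccccc3)c(C)c(O)c21
F4 | step 10 | benzyl 2-{[5-(benzyloxy)-7-hydroxy-6-methyl-1-oxo-1,3-dihydroisobenzofuran-4-yl]oxy}-3-formyl-4-methoxy-6-methylbenzoate | O=C1OCc2c(Oc3c(C=O)c(OC)cc(C)c3C(=O)OCc3ccccc3)c(OCc3ccccc3)c(C)c(O)c21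
F5 | step 10 | benzyl 2-{[5-(benzyloxy)-7-methoxy-6-methyl-1-oxo-1,3-dihydroisobenzofuran-4-yl]oxy}-3-formyl-4-methoxy-6-methylbenzoate | O=C1OCc2c(Oc3c(C=O)c(OC)cc(C)c3C(=O)OCc3ccccc3)c(OCc3ccccc3)c(C)c(OC)c21
F6 | step 10 | 3-formyl-2-[(5-hydroxy-7-methoxy-6-methyl-1-oxo-1,3-dihydroisobenzofuran-4-yl)oxy]-4-methoxy-6-methylbenzoic acid | O=C1OCc2c(Oc3c(C=O)c(OC)cc(C)c3C(=O)O)c(O)c(C)c(OC)c21
F7 | step 13 | geminal diacetate of 18 | Cc1cc(OC)c(C(OC(C)=O)OC(C)=O)c2c1C(=O)Oc1c(C)c(OC)c3c(c1O2)COC3=O
F8 | step 13 | dibromide of F7 (ring B CH2Br, lactone CHBr, racemic) | Cc1cc(OC)c(C(OC(C)=O)OC(C)=O)c2c1C(=O)Oc1c(CBr)c(OC)c3c(c1O2)C(Br)OC3=O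
F9 | step 13 | racemic 3,8-di-O-methyl ether of the target | Cc1cc(OC)c(C=O)c2c1C(=O)Oc1c(CO)c(OC)c3c(c1O2)C(O)OC3=O
F0 | step 16 | none | none
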